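How much target does 100 µM of initiator win from 0.020 M of substrate in 12 min?

    2 initiating radical → ended chains B (k1 = 1.3 × 10⁷ M⁻¹ s⁻¹)
    initiator → 2 initiating radical (k2 = 0.0149 s⁻¹)
    gas ⇌ coupling partner, rate k3*(csat - [coupling partner]) (k3 = 0.0593 s⁻¹, csat = 4.2 mM)
    coupling partner + chain carrier → target + initiating radical (k4 = 56400 M⁻¹ s⁻¹)
    substrate + initiating radical → chain carrier (k5 = 8540 M⁻¹ s⁻¹)
    2 chain carrier → ended chains A (k6 = 2.5 × 10⁶ M⁻¹ s⁻¹)

substrate 0.020 M; gas 4.2 mM (held); initiator 100 µM; time 12 min

- a species is counted by the substrate in it: one ended chains A counts as two
- for a step with 2 of a species take k times the square, and two of it per event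
- at the start none of coupling partner is dissolved
- run time (flask): 12 min

* target at 12 min, in percent of the substrate charged
* concentration of coupling partner in solution at 3.0 min, in percent of saturation
* the change that raises the amount of target at 12 min, in percent of the substrate charged most ("none" if none brings more than 2 percentage points) (Thursday's / Tuesday's / none)
* amount of target at 12 min, in percent of the substrate charged, after Tuesday's

- Thursday's: doubling the transfer coefficient of step 3, all else as stated
- Tuesday's: doubling the saturation concentration of gas, all else as stated

The ledger is kept in initiator, whose half-life of 0.775 min is much shorter than the run. First entry: each initiator pays out two initiating radicals. Second entry: these radicals are not consumed by the chain, since the chain carrier hands one back each time it makes a target. Third entry: radicals leave in pairs, so each initiator closes as one ended chain, A or B.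

With the two chain steps running at equal rates and the coupling partner near saturation, [chain carrier]/[initiating radical] is 0.721. Balancing making against loss gives [initiating radical]² as the initiator's decay rate over K, the radical coupling constant plus the carrier's times that ratio squared: 1.43 × 10⁷ M⁻¹ s⁻¹. At the start, a radical is lost at 8.39 s⁻¹ but adds to substrate at 171 s⁻¹, so it mostly goes round.

Summing over the decaying initiator gives the reach, the natural log of substrate charged over substrate left at the dead end, 0.370. It grows as the square root of the initiator charge. My reckoning is y = 30.9%, perhaps a little high, since the partner starts at nothing. The reach takes the partner at saturation, so the transfer coefficient is absent from it and it gives Thursday's no figure; Thursday's can shorten the partner's filling, which takes about 16.9 s, less than the initiator's half-life, so I expect a small gain. Tuesday's lowers the ratio to 0.360 and gives 31.8%, a gain of 0.90 percentage points, less than the threshold, so my choice is none.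

The forecast gave 31.5% (29.5% to 33.5%), above my figure, with 95%, none and 32.3%, holding the target rate “nearly independent of the partner concentration”.

The flask gives 29.8%, 94.7%, none and 31.2%, with gains of 0.7 points for Thursday's and 1.5 points for Tuesday's. The books close: ended chains A at 0.199% of the substrate, counted two to a chain, plus ended chains B at 8.01 × 10⁻⁵ M, make 100 µM of ended chains. Scaled to 147 µM of initiator, where the run has moved y by 5 points, the reach moves it by 5.2 points.

In the neighbour flask with 4.0 × 10⁻⁵ M of initiator, the reach shrinks to 0.234 and promises 20.9% of target. That flask gives 20.1%, with 79.8% of its substrate left.

The rate constants belong to no real substance.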